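**Retrosynthetic overview**
- Target ⇒ both phenolic C–OH bonds are made last, in one operation, from the corresponding bis(aryl chloride); the two chlorines serve as inert phenol placeholders. This double aryl C–O bond formation is the key step.
- Bis(aryl chloride) ⇒ Friedel–Crafts benzylation of 3-chloro-3′,5′-dimethoxybibenzyl with 4-chlorobenzyl alcohol; ring A (dimethoxy) is the only activated ring.
- Bibenzyl ⇒ copper-catalysed sp3–sp3 coupling of 3,5-dimethoxybenzyl bromide with the Grignard reagent from 3-chlorobenzyl chloride.
- No ring is formed: rings A (dimethoxy), B (3-hydroxyphenyl) and C (4-hydroxyphenyl) are bought as benzenes and joined A–B first, then A–C.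

Assumption: the target SMILES contains no stereocentre or stereogenic double bond, so the compound is achiral and no stereocontrol is needed.

**Route**

Step 1
Reactants: 1 3-chlorobenzyl chloride; 2 3,5-dimethoxybenzyl bromide
Product: 4 1-[2-(3-chlorophenyl)ethyl]-3,5-dimethoxybenzene, via (3-chlorobenzyl)magnesium chloride 3 (not isolated)
Conditions: Mg, 2-MeTHF, 0 °C; then 2 (0.8 equiv), Li2CuCl4 (3 mol%), THF, −20 °C → rt
Reagents that add atoms: none
Why: Magnesium inserts only into the benzylic C–Cl bond (the aryl C–Cl bond is inert here), and the benzyl Grignard then couples with the benzylic bromide in a copper-catalysed Kumada-type (Kochi) sp3–sp3 coupling; no stereocentre is formed.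

Step 2
Reactants: 4 1-[2-(3-chlorophenyl)ethyl]-3,5-dimethoxybenzene (1.5 equiv, excess recovered); 5 4-chlorobenzyl alcohol
Product: 6 1-[(4-chlorophenyl)methyl]-2-[2-(3-chlorophenyl)ethyl]-4,6-dimethoxybenzene
Conditions: TfOH (10 mol%), HFIP, rt → 50 °C
Reagents that add atoms: none
Why: Friedel–Crafts benzylation, in which TfOH/HFIP ionises 5 and the benzylic electrophile attacks ring A (both chloroarene rings are deactivated) at the position para to one OMe and ortho to the other, which is doubly represented and favoured over the site between the two methoxy groups; no stereocentre is formed.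

Step 3
Reactants: 6 1-[(4-chlorophenyl)methyl]-2-[2-(3-chlorophenyl)ethyl]-4,6-dimethoxybenzene
Product: 7 3-[2-[2-[(4-hydroxyphenyl)methyl]-3,5-dimethoxyphenyl]ethyl]phenol (gymconopin D)
Conditions: N2O (2 bar), NiBr2(dme) (10 mol%), 4,4′,4″-tri-tert-butyl-2,2′:6′,2″-terpyridine (12 mol%), Zn (4 equiv), NaI (20 mol%), DMA, 60 °C; then 1 M HCl
Reagents that add atoms: nitrous oxide, [N-]=[N+]=O
Why: Proposed new method: nickel-catalysed reductive oxygen-atom insertion from N2O into unactivated aryl C–Cl bonds, run on both chlorides in one flask; zerovalent nickel on the electron-rich tridentate ligand adds each Ar–Cl (helped by 60 °C and iodide), Zn reduces the divalent aryl–nickel halide to a monovalent aryl–nickel species that binds N2O and passes its oxygen into the Ni–C bond with loss of N2 (a Baeyer–Villiger-like aryl shift from nickel to oxygen), and the nickel aryloxide hands the phenoxide to zinc, so no phenoxide/aryl chloride coupling to diaryl ethers can occur; the closest known reaction type is the nickel-catalysed N2O hydroxylation of aryl iodides and bromides, which to my knowledge has not been extended to aryl chlorides, and the chloride activation borrows from nickel/tridentate-nitrogen-ligand reductive couplings of aryl chlorides.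

**Compound list**

1 | 3-chlorobenzyl chloride | ClCc1cccc(Cl)c1 | starting material
2 | 3,5-dimethoxybenzyl bromide | COc1cc(CBr)cc(OC)c1 | starting material
3 | (3-chlorobenzyl)magnesium chloride | Cl[Mg]Cc1cccc(Cl)c1 | intermediate (not isolated)
4 | 1-[2-(3-chlorophenyl)ethyl]-3,5-dimethoxybenzene | COc1cc(CCc2cccc(Cl)c2)cc(OC)c1 | intermediate
5 | 4-chlorobenzyl alcohol | OCc1ccc(Cl)cc1 | starting material
6 | 1-[(4-chlorophenyl)methyl]-2-[2-(3-chlorophenyl)ethyl]-4,6-dimethoxybenzene | COc1cc(CCc2cccc(Cl)c2)c(Cc2ccc(Cl)cc2)c(OC)c1 | intermediate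
7 | 3-[2-[2-[(4-hydroxyphenyl)methyl]-3,5-dimethoxyphenyl]ethyl]phenol (gymconopin D, achiral) | COc1cc(CCc2cccc(O)c2)c(Cc2ccc(O)cc2)c(OC)c1 | target

**Step count and risks**

Total step count: 3. Longest linear sequence: 3 steps (1 → 4 → 6 → 7).

Steps most likely to fail:

Step 3 (the proposed new reaction). The risks are slow oxidative addition of the aryl chlorides, hydrodechlorination, reductive biaryl coupling to oligomers, and stopping at the mono-phenol. The fallback uses known chemistry, sets out from 6 and comes back at 7. Double Miyaura borylation of 6 (B2pin2, Pd2(dba)3/XPhos, KOAc, dioxane, 100 °C) gives 1-[(4-Bpin-phenyl)methyl]-2-[2-(3-Bpin-phenyl)ethyl]-4,6-dimethoxybenzene F5 (Bpin = 4,4,5,5-tetramethyl-1,3,2-dioxaborolan-2-yl). Oxidation with H2O2/NaOH in THF/H2O at 0 °C (boron-to-oxygen aryl migration) then gives 7.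

Step 2. The risks are the regioisomer benzylated between the two methoxy groups and over-benzylation of ring A. The fallback sets out from 4 and comes back at 6. NBS in MeCN at 0 °C brominates 4 para to a methoxy group and ortho to the side chain, a reliably selective reaction for 3,5-dimethoxyalkylbenzenes, to give 2-bromo-1-[2-(3-chlorophenyl)ethyl]-3,5-dimethoxybenzene F3. Br/Li exchange (n-BuLi, THF, −78 °C; the aryl chloride survives) and addition to commercial 4-chlorobenzaldehyde (O=Cc1ccc(Cl)cc1) gives racemic (4-chlorophenyl){2-[2-(3-chlorophenyl)ethyl]-4,6-dimethoxyphenyl}methanol F4. Ionic reduction of this doubly benzylic, dimethoxy-stabilised carbinol (Et3SiH, TFA, CH2Cl2, 0 °C) gives 6 as a single regioisomer.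

Step 1. The risks are Wurtz homocoupling during Grignard formation and halogen–magnesium scrambling, which give symmetrical bibenzyls that are hard to separate from 4. The fallback sets out from 1 and comes back at 4. Arbuzov reaction of 1 with P(OEt)3 (neat, 130 °C) gives diethyl [(3-chlorophenyl)methyl]phosphonate F1. Horner–Wadsworth–Emmons olefination with commercial 3,5-dimethoxybenzaldehyde (COc1cc(C=O)cc(OC)c1; NaH, THF, 0 °C → rt) gives (E)-1-chloro-3-[2-(3,5-dimethoxyphenyl)ethenyl]benzene F2. Diimide reduction (TsNHNH2, NaOAc, THF/H2O, reflux) saturates the alkene without touching the C–Cl bond and gives 4.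

**Further compounds**

F1 | step 1 | diethyl [(3-chlorophenyl)methyl]phosphonate | CCOP(=O)(Cc1cccc(Cl)c1)OCC
F2 | step 1 | (E)-1-chloro-3-[2-(3,5-dimethoxyphenyl)ethenyl]benzene | COc1cc(/C=C/c2cccc(Cl)c2)cc(OC)c1
F3 | step 2 | 2-bromo-1-[2-(3-chlorophenyl)ethyl]-3,5-dimethoxybenzene | COc1cc(CCc2cccc(Cl)c2)c(Br)c(OC)c1
F4 | step 2 | (4-chlorophenyl){2-[2-(3-chlorophenyl)ethyl]-4,6-dimethoxyphenyl}methanol (racemic) | COc1cc(CCc2cccc(Cl)c2)c(C(O)c2ccc(Cl)cc2)c(OC)c1
F5 | step 3 | 1-[(4-Bpin-phenyl)methyl]-2-[2-(3-Bpin-phenyl)ethyl]-4,6-dimethoxybenzene | COc1cc(CCc2cccc(B3OC(C)(C)C(C)(C)O3)c2)c(Cc2ccc(B3OC(C)(C)C(C)(C)O3)cc2)c(OC)c1
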